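**Strategy.** Everything rests on cutting the saturated chain between C2 and C3 (C1 = benzylic carbon, C17 = methyl). C1–C2 is traced back to the vinyl group of a bis-silylated 3,5-dihydroxystyrene, C3 to the CH2Br terminus of a complete C15 chain that already holds both Z olefins (C8=C9, C14=C15) and the (S)-carbinol C12. In one operation, anti-Markovnikov hydroboration with 9-BBN followed by Pd/PCy3 alkyl–alkyl Suzuki–Miyaura coupling joins the two halves. The step exploits the 2-arylethyl unit on the resorcinol ring and the five-methylene spacer C3–C7 that insulates the bromide from the C8=C9 olefin. The chain arises from an L-glutamic-acid-derived lactone by Z-alkenylcuprate epoxide opening and a lactol Wittig reaction.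

Key step: step 8

Remark: 4 is taken as the commercial (S)-enantiomer (L-glutamic acid series), and lactol 9 is carried on as its mixture of anomers because the anomeric centre disappears in step 6.

**Step 1**
Reactants: 1 3,5-dihydroxybenzaldehyde
Product: 2 3,5-bis(tert-butyldimethylsilyloxy)benzaldehyde
Conditions: TBSCl (2.3 equiv), imidazole, DMF, rt
Reagents that add atoms: tert-butyldimethylsilyl chloride, CC(C)(C)[Si](C)(C)Cl
Why: Imidazole-promoted silylation of both phenols should be clean and masks the acidic OH groups that would otherwise consume ylide and 9-BBN later.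

**Step 2**
Reactants: 2 3,5-bis(tert-butyldimethylsilyloxy)benzaldehyde
Product: 3 3,5-bis(tert-butyldimethylsilyloxy)styrene
Conditions: Ph3PCH3Br, n-BuLi, THF, 0 °C; then 2, 0 °C → rt
Reagents that add atoms: methyltriphenylphosphonium bromide, C[P+](c1ccccc1)(c1ccccc1)c1ccccc1.[Br-]
Why: Wittig methylenation of an aromatic aldehyde with the preformed non-stabilised ylide should leave the aryl silyl ethers intact because no free base remains.

**Step 3**
Reactants: 4 (S)-5-(p-toluenesulfonyloxymethyl)dihydrofuran-2(3H)-one
Product: 6 methyl (4S)-4,5-epoxypentanoate, via hydroxy tosylate ester 5 (not isolated)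
Conditions: NaOMe (1.05 equiv), MeOH, 0 °C → rt
Reagents that add atoms: sodium methoxide, C[O-].[Na+]
Why: Methoxide opens the lactone by transesterification and the freed C4 alkoxide closes the epoxide by intramolecular Williamson displacement of the primary tosylate; no bond to the stereocentre is broken, so its configuration is retained.

**Step 4**
Reactants: 6 methyl (4S)-4,5-epoxypentanoate
Product: 8 (5S)-5-[(2Z)-pent-2-en-1-yl]dihydrofuran-2(3H)-one, via hydroxy ester 7 (not isolated)
Conditions: EtLi, CuBr·SMe2, Et2O, −40 °C; HC≡CH, −50 → −25 °C; then 6, −40 → −10 °C; aq NH4Cl; cat. TsOH, CH2Cl2, rt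
Reagents that add atoms: ethyllithium, [Li]CC; acetylene, C#C
Why: Syn-carbocupration of acetylene by lithium diethylcuprate (Normant carbocupration) gives the di-(Z)-but-1-enylcuprate with defined Z geometry, which should open the terminal epoxide at its CH2 carbon (SN2 cuprate epoxide opening) without attacking the ester; the γ-hydroxy ester then lactonises and the carbinol centre keeps its configuration.

**Step 5**
Reactants: 8 (5S)-5-[(2Z)-pent-2-en-1-yl]dihydrofuran-2(3H)-one
Product: 9 (5S)-5-[(2Z)-pent-2-en-1-yl]tetrahydrofuran-2-ol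
Conditions: DIBAL-H (1.1 equiv), CH2Cl2, −78 °C; Rochelle salt work-up
Reagents that add atoms: none
Why: Partial reduction of a γ-lactone by DIBAL-H at −78 °C stops at the aluminium hemiacetal and should give the lactol without touching the olefin or the stereocentre.

**Step 6**
Reactants: 9 (5S)-5-[(2Z)-pent-2-en-1-yl]tetrahydrofuran-2-ol
Product: 10 (6Z,10S,12Z)-pentadeca-6,12-diene-1,10-diol
Conditions: [Ph3P(CH2)6OH]Br (2.5 equiv), NaHMDS (5 equiv), THF, 0 °C; then 9, −78 °C → rt
Reagents that add atoms: (6-hydroxyhexyl)triphenylphosphonium bromide, OCCCCCC[P+](c1ccccc1)(c1ccccc1)c1ccccc1.[Br-]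
Why: Wittig olefination of the lactol through its open hydroxy-aldehyde form with a non-stabilised ylide under lithium-free conditions should give the Z olefin C8=C9 via the kinetic cis-oxaphosphetane, and it releases the C12 hydroxyl at the same time.

**Step 7**
Reactants: 10 (6Z,10S,12Z)-pentadeca-6,12-diene-1,10-diol
Product: 11 (3Z,6S,9Z)-15-bromopentadeca-3,9-dien-6-ol
Conditions: CBr4 (1.05 equiv), PPh3 (1.1 equiv), CH2Cl2, −20 → 0 °C
Reagents that add atoms: carbon tetrabromide, BrC(Br)(Br)Br
Why: In the Appel bromination the primary alkoxyphosphonium ion forms and is displaced much faster than the hindered secondary one, so limiting reagent at low temperature should give the primary bromide and leave the C12 hydroxyl and its configuration unchanged.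

**Step 8**
Reactants: 3 3,5-bis(tert-butyldimethylsilyloxy)styrene; 11 (3Z,6S,9Z)-15-bromopentadeca-3,9-dien-6-ol
Product: 13 (3Z,6S,9Z)-17-[3,5-bis(tert-butyldimethylsilyloxy)phenyl]heptadeca-3,9-dien-6-ol, via B-alkyl-9-BBN 12 (not isolated)
Conditions: 3 (1.35 equiv), 9-BBN (1.30 equiv), THF, 0 °C → rt; then 11 (1.0 equiv), Pd(OAc)2 (5 mol %), PCy3 (10 mol %), K3PO4·H2O (1.5 equiv), THF, rt
Reagents that add atoms: none
Why: 9-BBN adds syn and anti-Markovnikov across the vinyl group of 3 and places boron on the terminal carbon (the future C2) to give 12; Pd(0)/PCy3 then inserts into the primary C–Br bond of 11 by an SN2-type oxidative addition, the base-activated borate transfers its primary 2-arylethyl group in preference to the secondary cyclooctyl B–C bonds, and reductive elimination forges the C2–C3 sp3–sp3 bond. The closest known reaction type is the Suzuki–Miyaura coupling of B-alkyl-9-BBN reagents with unactivated primary alkyl bromides bearing β-hydrogens under Pd(OAc)2/PCy3/K3PO4·H2O. No ring is closed and no stereocentre is created; C12 and both Z olefins are spectators. The selectivities needed are regioselective hydroboration (secured by the aryl group and the bulk of 9-BBN), absence of residual B–H that could attack the chain olefins (secured by the slight excess of 3 over 9-BBN before 11 is added), and reductive elimination outrunning β-hydride elimination (secured by the bulky, electron-rich PCy3). The five-methylene spacer C3–C7 keeps the C–Br bond remote from the C8=C9 olefin, so no π-allyl, chain-walking or cyclisation pathway is open, and the mild hydrated phosphate base at room temperature should spare the aryl silyl ethers and the free C12 hydroxyl.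

**Step 9**
Reactants: 13 (3Z,6S,9Z)-17-[3,5-bis(tert-butyldimethylsilyloxy)phenyl]heptadeca-3,9-dien-6-ol
Product: 14 5-[(8Z,12S,14Z)-12-hydroxyheptadeca-8,14-dien-1-yl]benzene-1,3-diol
Conditions: TBAF (2.2 equiv), AcOH (2.2 equiv), THF, 0 °C, under argon
Reagents that add atoms: none
Why: Fluoride-induced cleavage of the two aryl silyl ethers, buffered with acetic acid so that no free resorcinolate is exposed, should release the target without affecting the Z olefins or the secondary alcohol.

**Compound list**

1 | 3,5-dihydroxybenzaldehyde | O=Cc1cc(O)cc(O)c1 | starting material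
2 | 3,5-bis(tert-butyldimethylsilyloxy)benzaldehyde | O=Cc1cc(O[Si](C)(C)C(C)(C)C)cc(O[Si](C)(C)C(C)(C)C)c1 | intermediate
3 | 3,5-bis(tert-butyldimethylsilyloxy)styrene | C=Cc1cc(O[Si](C)(C)C(C)(C)C)cc(O[Si](C)(C)C(C)(C)C)c1 | intermediate
4 | (S)-5-(p-toluenesulfonyloxymethyl)dihydrofuran-2(3H)-one | Cc1ccc(cc1)S(=O)(=O)OC[C@@H]1CCC(=O)O1 | starting material
5 | methyl (4S)-4-hydroxy-5-(p-toluenesulfonyloxy)pentanoate (formed as its sodium alkoxide, not isolated) | COC(=O)CC[C@H](O)COS(=O)(=O)c1ccc(C)cc1 | intermediate
6 | methyl (4S)-4,5-epoxypentanoate | COC(=O)CC[C@H]1CO1 | intermediate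
7 | methyl (4S,6Z)-4-hydroxynon-6-enoate (not isolated) | CC/C=C\C[C@@H](O)CCC(=O)OC | intermediate
8 | (5S)-5-[(2Z)-pent-2-en-1-yl]dihydrofuran-2(3H)-one | CC/C=C\C[C@@H]1CCC(=O)O1 | intermediate
9 | (5S)-5-[(2Z)-pent-2-en-1-yl]tetrahydrofuran-2-ol (mixture of anomers) | CC/C=C\C[C@@H]1CCC(O)O1 | intermediate
10 | (6Z,10S,12Z)-pentadeca-6,12-diene-1,10-diol | CC/C=C\C[C@@H](O)CC/C=C\CCCCCO | intermediate
11 | (3Z,6S,9Z)-15-bromopentadeca-3,9-dien-6-ol | CC/C=C\C[C@@H](O)CC/C=C\CCCCCBr | intermediate
12 | 9-{2-[3,5-bis(tert-butyldimethylsilyloxy)phenyl]ethyl}-9-borabicyclo[3.3.1]nonane (not isolated) | CC(C)(C)[Si](C)(C)Oc1cc(CCB2C3CCCC2CCC3)cc(O[Si](C)(C)C(C)(C)C)c1 | intermediate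
13 | (3Z,6S,9Z)-17-[3,5-bis(tert-butyldimethylsilyloxy)phenyl]heptadeca-3,9-dien-6-ol | CC/C=C\C[C@@H](O)CC/C=C\CCCCCCCc1cc(O[Si](C)(C)C(C)(C)C)cc(O[Si](C)(C)C(C)(C)C)c1 | intermediate
14 | 5-[(8Z,12S,14Z)-12-hydroxyheptadeca-8,14-dien-1-yl]benzene-1,3-diol | CC/C=C\C[C@@H](O)CC/C=C\CCCCCCCc1cc(O)cc(O)c1 | target

**Step count and risks**

Total steps: 9. Longest linear sequence: 7 (steps 3–9, from 4 to 14).

Steps most likely to fail:

1. Step 8. β-Hydride elimination from the alkylpalladium intermediates, or slow transmetalation of the homobenzylic borane, could consume the bromide by reduction or elimination; any Pd–H formed could also isomerise the Z olefins. The fallback sets out from 3 and 11 and returns at 13, replacing the boron/palladium coupling by a copper-catalysed Grignard alkyl–alkyl coupling. Styrene 3 is hydroborated to 12 as before and oxidised with sodium perborate to 2-[3,5-bis(tert-butyldimethylsilyloxy)phenyl]ethanol F1. Appel bromination (CBr4, PPh3) should give 1-(2-bromoethyl)-3,5-bis(tert-butyldimethylsilyloxy)benzene F2, and magnesium insertion in THF the Grignard reagent 2-[3,5-bis(tert-butyldimethylsilyloxy)phenyl]ethylmagnesium bromide F3. Bromide 11, first converted to its magnesium alkoxide with one equivalent of MeMgBr, is then coupled with F3 under Li2CuCl4 catalysis (THF/NMP, −20 → 0 °C) to give 13.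

2. Step 6. Stereochemical drift of the oxaphosphetane in the presence of the γ-oxido group, or sluggish opening of the lactol, could erode the Z selectivity at C8=C9. The fallback sets out from 9 and returns at 10 and fixes the geometry by syn-hydrogenation of an alkyne instead. Seyferth–Gilbert homologation of 9 with the Ohira–Bestmann reagent (K2CO3, MeOH) should give (5S,7Z)-dec-7-en-1-yn-5-ol F4. Its dianion (n-BuLi, 2.1 equiv, THF/DMPU) is C-alkylated with 2-(5-bromopentyloxy)tetrahydropyran to give (3Z,6S)-15-(tetrahydropyran-2-yloxy)pentadec-3-en-9-yn-6-ol F5. Lindlar semihydrogenation (Pd/CaCO3–Pb, quinoline, H2) gives (3Z,6S,9Z)-15-(tetrahydropyran-2-yloxy)pentadeca-3,9-dien-6-ol F6, and PPTS in MeOH removes the acetal to give 10.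

3. Step 4. Incomplete carbocupration or multiple acetylene insertion, and incomplete transfer of the alkenyl group to the epoxide in competition with attack on the ester, could lower conversion and geometric purity. The fallback sets out from 6 and returns at 8. Lithium but-1-ynide (but-1-yne, n-BuLi) with BF3·OEt2 in THF at −78 °C opens the epoxide to methyl (4S)-4-hydroxynon-6-ynoate F7. This lactonises on acidic work-up to (5S)-5-(pent-2-yn-1-yl)dihydrofuran-2(3H)-one F8, and Lindlar semihydrogenation gives 8.

**Further compounds**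

F1 | step 8 | 2-[3,5-bis(tert-butyldimethylsilyloxy)phenyl]ethanol | OCCc1cc(O[Si](C)(C)C(C)(C)C)cc(O[Si](C)(C)C(C)(C)C)c1
F2 | step 8 | 1-(2-bromoethyl)-3,5-bis(tert-butyldimethylsilyloxy)benzene | BrCCc1cc(O[Si](C)(C)C(C)(C)C)cc(O[Si](C)(C)C(C)(C)C)c1
F3 | step 8 | 2-[3,5-bis(tert-butyldimethylsilyloxy)phenyl]ethylmagnesium bromide | Br[Mg]CCc1cc(O[Si](C)(C)C(C)(C)C)cc(O[Si](C)(C)C(C)(C)C)c1
F4 | step 6 | (5S,7Z)-dec-7-en-1-yn-5-ol | CC/C=C\C[C@@H](O)CCC#C
F5 | step 6 | (3Z,6S)-15-(tetrahydropyran-2-yloxy)pentadec-3-en-9-yn-6-ol | CC/C=C\C[C@@H](O)CCC#CCCCCCOC1CCCCO1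
F6 | step 6 | (3Z,6S,9Z)-15-(tetrahydropyran-2-yloxy)pentadeca-3,9-dien-6-ol | CC/C=C\C[C@@H](O)CC/C=C\CCCCCOC1CCCCO1
F7 | step 4 | methyl (4S)-4-hydroxynon-6-ynoate | CCC#CC[C@@H](O)CCC(=O)OC
F8 | step 4 | (5S)-5-(pent-2-yn-1-yl)dihydrofuran-2(3H)-one | CCC#CC[C@@H]1CCC(=O)O1
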